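## Structural features

The target is a guaiane (hydroazulene) ester: a five-membered ring A (C1–C5) fused through C1 and C5 to a seven-membered ring B (C1, C5–C10), with a tetrasubstituted C1=C10 alkene that carries the C14 methyl group on C10. Five stereocentres run in an unbroken row from C4 to C8: a tertiary carbinol (C4, with C15), the ring-fusion methine (C5), a free secondary carbinol (C6), the isopropyl-bearing methine (C7) and the carbinol esterified by 4-hydroxybenzoic acid (C8). Read from the SMILES, the configuration is 4S,5S,6R,7S,8S: the C4 methyl, H6, H7 and the C8 ester oxygen lie on the face of H5, while the C4 hydroxyl, the C6 hydroxyl and the isopropyl group lie on the other face. The C6 hydroxyl is therefore cis to both of its carbon-substituted neighbours and 1,3-syn to the C4 hydroxyl. Fragile points are the tertiary homoallylic alcohol (loss of water), the 1(10) alkene (it can slip into conjugation whenever C8 is a ketone), the O6/O8 pair (acyl migration) and the free phenol. The real difficulty is stereochemical: five contiguous centres on a flexible seven-membered ring, with O6 on the more hindered face, and three hydroxyls to be told apart at the end. The key step uses the fact that ring B carries methyl on C10, oxygen on C8 and isopropyl on C7 in the pattern of thymol, so C1 and C6–C10 can start as a benzene ring and C5 as a carbene carbon tethered through C2–C4.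

## Logic of the disconnections

17 to 16: only the phenolic O–acetyl bond is cut. The phenol must be masked while the ester is made. The forward step has to remove an aryl acetate without touching the alkyl aryl ester at C8 or moving it to O6.

16 to 14 and 15: the C8–O acyl bond is cut, so the aromatic acid enters last and convergently. This strips the target to its triol core. The acylation must choose O8 over the tertiary O4 and over O6, which is flanked by C5 and C7.

14 to 13: the C8–H bond is cut. With C8 as a ketone, O6 can deliver hydride to C8 on its own face, which gives the 1,3-anti diol. One stereocentre disappears and C7 becomes an epimerisable α-carbon. The reduction must be truly intramolecular.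

13 to 11 (through 12): the C6–O and C7–H bonds are cut, formally water across an enone. An untethered nucleophile is expected to reach C6 from the H5 face, which is the wrong one. O4 sits 1,3 to C6 on the correct face, so the oxygen is delivered from a tether on O4. Two stereocentres are removed. The forward step needs the hemiester of a tertiary alcohol to form and C7 to be protonated to the more stable epimer.

11 to 10: the O–Si bond of a silyl dienol ether is cut, together with the C9–H bond formed on its cleavage. In 11 the C1=C10 alkene is β,γ to the C8 ketone, the kinetic and not the conjugated arrangement. It must come from an enolate protonated at C9. Acid hydrolysis of an alkyl dienol ether would be expected to protonate the far end (C1) of the 1-alkoxydiene and move the double bond. For this reason the arene oxygen is carried as a silyl ether from step 1. The step needs buffered fluoride at low temperature.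

10 to 9: the C4–C15 bond is cut. The ring A ketone left by the diazoketone becomes the tertiary carbinol, and C5 directs the addition. After it, C4 is a centre that cannot epimerise and takes over the relay from C5. The methyl donor must be non-basic, because H5 of 9 is α to the ketone and doubly allylic.

9 to 7 (through 8): the C1–C5 and C5–C6 bonds are cut. One step gives both rings, two skeletal bonds, the C5 stereocentre, the C1=C10 alkene, a masked C8 ketone and the C6=C7 alkene. The precursor is a flat arene with a three-atom tether. The step must choose one of two ortho bonds and one carbenoid face, and must avoid aromatic substitution.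

7 to 5 (through 6): the C=N2 unit on the terminal carbon is cut. Diazo transfer to a methyl ketone avoids diazomethane and acid chlorides. The methyl side must be activated regioselectively.

5 to 3 and 4: the aryl–C2 bond is cut. The tether must hold exactly two CH2 groups between arene and carbonyl so that ring A becomes five-membered. A Friedel–Crafts succinoylation and reduction sequence is ruled out, because it leaves three CH2 groups and, after homologation to the diazoketone, would close a six-membered ring. Compound 4 brings C2, C3, C4 and the future C5 in one C–C coupling. The forward step is an arylation that isomerises the allylic alcohol to the ketone.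

3 to 2: the C–I bond para to oxygen is cut. This carbon becomes C1. Regiocontrol comes from the oxygen substituent and from the bulk of its silyl group.

2 to 1: the O–Si bond is cut, which reaches the commercial phenol 1.

## Other disconnections considered

Alternative 1: The cut is C1–C2 of ring A together with C10–C14. In the forward sense, iodine–lithium exchange at C2 with t-BuLi, 5-exo-dig syn-carbolithiation across a C1≡C10 alkyne and methylation of the C10 vinyllithium with retention would give the alkylidenecyclopentane A1.
- In its favour: the position and geometry of the tetrasubstituted alkene are fixed by mechanism and cannot drift. C4 and C5 arrive as defined centres instead of depending on an untested asymmetric carbenoid reaction.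
- Against it here: A1 holds only ring A and 11 of the 15 skeletal carbons. C7 and the isopropyl group are missing. Ring B must still be closed between the C6 and C8 side chains, and C6, C7 and C8 are new stereocentres on a seven-membered ring that is formed late. The precursor of A1 needs an asymmetric synthesis of its own, and its propargylic H5 is exposed to t-BuLi.
- Comparison: on structure, the chosen plan forms both rings at once and has every skeletal carbon in place after step 6. On mechanism, alternative 1 is the better plan for alkene control, since the chosen plan must guard the 1(10) alkene at the stage of 11, and the two are about equal in hazard (t-BuLi against a diazoketone). On step economy the chosen plan is clearly shorter.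

Alternative 2: The cut is C8–C9. In the forward sense, Me2AlCl would activate a C8 aldehyde, the terminal CH2 of an isopropenyl group on C1 would attack it, and loss of H1 would give the guai-1(10)-ene A2 with a free C8 hydroxyl and silylated O4 and O6.
- In its favour: ring A can come from a cheap chiral-pool monoterpene by ring contraction. The C1=C10 alkene is formed where it is needed. A2 presents O8 as the only free hydroxyl, so the esterification site is unambiguous. On this point alternative 2 is better than the chosen plan, which relies on steric differentiation in step 10.
- Against it here: C4, C5, C6 and C7 must all be set in the open-chain precursor of A2, with several protecting-group steps. Closing a seven-membered ring by an ene reaction is slower than closing a six-membered one. Hydrogen may be lost from C14 instead of C1, which would give the exocyclic 10(14) alkene. The C8 configuration rests on the transition-state geometry, and a β-silyloxy aldehyde under a Lewis acid can eliminate.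
- Comparison: on structure, the chosen plan builds two rings in its key step and alternative 2 builds one. On mechanism, both carry a regiochemical risk of about equal weight (site of proton loss there, ortho bond and double-bond position here). On step economy the chosen plan should be shorter before the key step, and alternative 2 is equal or slightly shorter after it.

Alternative 3: The cut is C1–C5. In the forward sense, BF3·OEt2 would open the 4,5-epoxide of a ten-membered germacrene ring while C1 of the 1(10) alkene attacks C5 with inversion, and the C10 cation would lose H1 to give A3, the bis-silyl ether of the target.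
- In its favour: it follows the likely biogenesis. One step sets the ring fusion, the C4 carbinol (its configuration comes from the epoxide) and the alkene. A3 is a single deprotection from the target, so in endgame length alternative 3 is better than the chosen plan.
- Against it here: the precursor of A3 is a ten-membered ring with four stereocentres, a defined alkene and a cis epoxide. It is harder to make than anything in the chosen route (macrocyclisation, conformers, Cope rearrangement). The C10 cation can also lose H9 or a C14 hydrogen, or be trapped by a neighbouring oxygen.
- Comparison: on structure, both plans form the C1–C5 bond in the key step, but the chosen plan starts from an arene that costs five simple steps. On mechanism, the cation cascade is at least as hard to steer as the carbenoid step. On step economy, alternative 3 wins after the key step and should lose heavily before it.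

Key step: step 5

Remarks on the chemistry (assumptions, one line each):
- Guaiane numbering is used throughout (C14 on C10, C15 on C4, isopropyl on C7).
- The arene oxygen is carried as a triisopropylsilyl ether; this is a protecting-group change only, and the skeletons of the diazoketone 7 and the ring-expanded ketone 9 are unchanged.
- The sense of induction of Rh2(PTTL)4, dirhodium tetrakis[N-phthaloyl-tert-leucinate], on this arene is not known in advance; the catalyst enantiomer that favours 9 would be used.
- In step 8 the enantiomer of the amine–thiourea promoter that matches the substrate would be used.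

## Route

Step 1
Reactants: 1 thymol
Product: 2 tri(propan-2-yl)[5-methyl-2-(propan-2-yl)phenoxy]silane
Conditions: i-Pr3SiCl, imidazole, DMF, 50 °C
Reagents that add atoms: chlorotri(propan-2-yl)silane, CC(C)[Si](Cl)(C(C)C)C(C)C
Why: O-silylation of a phenol with a silyl chloride and imidazole; the bulky silyl ether withstands the base, palladium and carbenoid steps and later lets the C8 enol ether be opened by fluoride instead of acid.

Step 2
Reactants: 2 tri(propan-2-yl)[5-methyl-2-(propan-2-yl)phenoxy]silane
Product: 3 [4-iodo-5-methyl-2-(propan-2-yl)phenoxy]tri(propan-2-yl)silane
Conditions: N-iodosuccinimide, CF3CO2H (10 mol %), MeCN, rt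
Reagents that add atoms: N-iodosuccinimide, O=C1CCC(=O)N1I
Why: Electrophilic aromatic iodination; oxygen directs para (the future C1), and the only other activated position lies between the bulky silyloxy group and the methyl group.

Step 3
Reactants: 3 [4-iodo-5-methyl-2-(propan-2-yl)phenoxy]tri(propan-2-yl)silane; 4 but-3-en-2-ol
Product: 5 4-[2-methyl-5-(propan-2-yl)-4-{[tri(propan-2-yl)silyl]oxy}phenyl]butan-2-one
Conditions: Pd(OAc)2 (3 mol %), n-Bu4NCl, NaHCO3, DMF, 50 °C
Reagents that add atoms: none
Why: Heck arylation of an allylic alcohol under Jeffery conditions: zerovalent palladium formed in the flask inserts into the C–I bond, the aryl group adds to the terminal alkene carbon, and β-hydride elimination toward the carbinol gives the enol and hence the saturated methyl ketone. The tether has exactly two CH2 groups between arene and carbonyl.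

Step 4
Reactants: 5 4-[2-methyl-5-(propan-2-yl)-4-{[tri(propan-2-yl)silyl]oxy}phenyl]butan-2-one
Product: 7 1-diazo-4-[2-methyl-5-(propan-2-yl)-4-{[tri(propan-2-yl)silyl]oxy}phenyl]butan-2-one, via trifluoroacetyl diketone 6 (not isolated)
Conditions: LiN(SiMe3)2, THF, −78 °C, then CF3CO2CH2CF3; then 4-acetamidobenzenesulfonyl azide, Et3N, H2O (1 equiv), MeCN, rt
Reagents that add atoms: 4-acetamidobenzenesulfonyl azide, CC(=O)Nc1ccc(cc1)S(=O)(=O)N=[N+]=[N-]; 2,2,2-trifluoroethyl trifluoroacetate, O=C(OCC(F)(F)F)C(F)(F)F (its CF3CO group stays only in 6)
Why: Detrifluoroacetylative diazo transfer (Danheiser): the kinetic enolate on the methyl side is trifluoroacetylated, and the activated diketone 6 takes up the diazo group while the trifluoroacetyl group leaves on the sulfonamide. No diazomethane or acid chloride is needed, and the azide chosen is among the less shock-sensitive sulfonyl azides.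

Step 5
Reactants: 7 1-diazo-4-[2-methyl-5-(propan-2-yl)-4-{[tri(propan-2-yl)silyl]oxy}phenyl]butan-2-one
Product: 9 (8aR)-4-methyl-7-(propan-2-yl)-6-{[tri(propan-2-yl)silyl]oxy}-3,8a-dihydroazulen-1(2H)-one, via norcaradiene 8 (not isolated)
Conditions: Rh2(PTTL)4 (1 mol %, enantiomer giving (8aR)-9), CH2Cl2, 0 °C to rt, slow addition of 7; filtration through neutral alumina
Reagents that add atoms: none
Why: Rh2(PTTL)4 expels N2 from 7 to give an electrophilic rhodium carbenoid at C5, which cyclopropanates the arene C1–C6 bond (forming C1–C5 and C5–C6) to the norcaradiene 8. Thermally allowed six-electron disrotatory opening of the C1–C6 bond of 8 then gives the cycloheptatriene 9. The closest known reaction type is the intramolecular Buchner reaction of 1-diazo-4-arylbutan-2-ones to 3,8a-dihydroazulen-1(2H)-ones, for which chiral dirhodium carboxylates and copper bis(oxazoline) complexes are established catalysts. Ring A closes in a 5-exo sense when the tethered carbenoid carbon bonds to the ipso carbon C1, and ring B arises by one-carbon expansion of the benzene ring (cyclopropanation followed by electrocyclic opening). C5 is the only stereocentre that remains, and it is set by the chiral carboxylate ligands, which decide which face of the carbenoid meets the arene; the two further centres of 8 follow from the cis fusion and vanish on opening. The step needs site selectivity between the two ortho bonds and chemoselectivity against aromatic substitution: the methyl group on C10 disfavours addition across C1–C10, C6 carries only hydrogen, and a non-fluorinated carboxylate catalyst under acid-free conditions should hold back the zwitterionic path to the 2-tetralone. 9 would be kept cold, free of acid and base, and used at once, because H5 is α to the ketone and doubly allylic.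

Step 6
Reactants: 9 (8aR)-4-methyl-7-(propan-2-yl)-6-{[tri(propan-2-yl)silyl]oxy}-3,8a-dihydroazulen-1(2H)-one
Product: 10 (1S,8aR)-1,4-dimethyl-7-(propan-2-yl)-6-{[tri(propan-2-yl)silyl]oxy}-1,2,3,8a-tetrahydroazulen-1-ol
Conditions: MeLi, CeCl3 (dried), THF, −78 °C; pH 7 buffer
Reagents that add atoms: methyllithium, [Li]C
Why: Organocerium 1,2-addition to an easily enolised ketone; MeCeCl2 is nucleophilic but hardly basic, so H5 should stay in place. C6 of ring B covers one face of the ring A carbonyl, so methyl should enter from the H5 face and leave the C4 hydroxyl on the side of C6; this sets C4 as a centre that cannot epimerise.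

Step 7
Reactants: 10 (1S,8aR)-1,4-dimethyl-7-(propan-2-yl)-6-{[tri(propan-2-yl)silyl]oxy}-1,2,3,8a-tetrahydroazulen-1-ol
Product: 11 (1S,8aR)-1-hydroxy-1,4-dimethyl-7-(propan-2-yl)-1,2,3,8a-tetrahydroazulen-6(5H)-one (= 4-hydroxyguaia-1(10),6-dien-8-one)
Conditions: n-Bu4NF, AcOH, THF, −40 to 0 °C
Reagents that add atoms: none
Why: Fluoride cleavage of a silyl enol ether with a proton source present; the dienolate should be protonated under kinetic control at its α-carbon C9, which frees the C8 ketone conjugated with C6=C7 and keeps the C1=C10 alkene in its β,γ position. Acid hydrolysis is avoided because it would be expected to protonate the distal carbon C1.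

Step 8
Reactants: 11 (1S,8aR)-1-hydroxy-1,4-dimethyl-7-(propan-2-yl)-1,2,3,8a-tetrahydroazulen-6(5H)-one
Product: 13 (1S,7S,8S,8aS)-1,8-dihydroxy-1,4-dimethyl-7-(propan-2-yl)-1,2,3,7,8,8a-hexahydroazulen-6(5H)-one (= (4S,5S,6S,7S)-4,6-dihydroxyguai-1(10)-en-8-one), via cyclic phenylboronate 12 (not isolated)
Conditions: PhB(OH)2, 1-[3,5-bis(trifluoromethyl)phenyl]-3-[trans-2-(dimethylamino)cyclohexyl]thiourea (10 mol %, matched enantiomer), 4 Å MS, toluene, rt; then 30% H2O2, aq. NaHCO3, THF, 0 °C
Reagents that add atoms: phenylboronic acid, OB(O)c1ccccc1 (one of its oxygen atoms becomes O6)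
Why: Boronic acid hemiester-directed intramolecular oxa-Michael addition of a δ-hydroxy enone: the hemiester on O4 holds an amine-activated B–OH group next to C6 on the face opposite to H5, and closure to the six-membered boronate 12 sets C6 syn to O4. C7, α to the ketone, should be protonated or equilibrated to the epimer with a pseudo-equatorial isopropyl group cis to O6, and the oxidative work-up releases the diol.

Step 9
Reactants: 13 (1S,7S,8S,8aS)-1,8-dihydroxy-1,4-dimethyl-7-(propan-2-yl)-1,2,3,7,8,8a-hexahydroazulen-6(5H)-one
Product: 14 (1S,6S,7R,8R,8aS)-1,4-dimethyl-7-(propan-2-yl)-1,2,3,5,6,7,8,8a-octahydroazulene-1,6,8-triol (= (4S,5S,6R,7R,8S)-guai-1(10)-ene-4,6,8-triol)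
Conditions: Me4NBH(OAc)3, MeCN/AcOH (1:1), −30 °C
Reagents that add atoms: none
Why: Evans–Saksena hydroxyl-directed reduction of a β-hydroxy ketone: O6 exchanges onto boron and delivers hydride to C8 on its own face through a six-membered transition state, which should give the 1,3-anti diol with O8 on the H5 face. The tertiary O4 is too far from C8 to compete.

Step 10
Reactants: 14 (1S,6S,7R,8R,8aS)-1,4-dimethyl-7-(propan-2-yl)-1,2,3,5,6,7,8,8a-octahydroazulene-1,6,8-triol; 15 4-acetoxybenzoic acid
Product: 16 (4S,5S,6R,7S,8S)-4,6-dihydroxyguai-1(10)-en-8-yl 4-acetoxybenzoate
Conditions: 1-ethyl-3-[3-(dimethylamino)propyl]carbodiimide hydrochloride (EDC·HCl), 4-(dimethylamino)pyridine (10 mol %), CH2Cl2, 0 °C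
Reagents that add atoms: none
Why: Steglich esterification; O8 is pseudo-equatorial with a CH2 neighbour, whereas O6 is pseudo-axial between C5 and C7 and O4 is tertiary, so one equivalent of the activated acid should go to O8. The acetate keeps the phenol from acylating itself.

Step 11
Reactants: 16 (4S,5S,6R,7S,8S)-4,6-dihydroxyguai-1(10)-en-8-yl 4-acetoxybenzoate
Product: 17 (4S,5S,6R,7S,8S)-4,6-dihydroxyguai-1(10)-en-8-yl 4-hydroxybenzoate (CNP0392039.1)
Conditions: NH3 (7 M in MeOH), THF, 0 °C
Reagents that add atoms: none
Why: Aminolysis of a phenolic acetate, which is far more electrophilic than the alkyl benzoate; once the phenol is free, its partial deprotonation deactivates the C8 ester further, and the short cold treatment should leave the ester on O8.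

## Compound list

1 | thymol | Cc1ccc(C(C)C)c(O)c1 | starting material
2 | tri(propan-2-yl)[5-methyl-2-(propan-2-yl)phenoxy]silane | Cc1ccc(C(C)C)c(O[Si](C(C)C)(C(C)C)C(C)C)c1 | intermediate
3 | [4-iodo-5-methyl-2-(propan-2-yl)phenoxy]tri(propan-2-yl)silane | Cc1cc(O[Si](C(C)C)(C(C)C)C(C)C)c(C(C)C)cc1I | intermediate
4 | but-3-en-2-ol (racemic; its stereocentre is lost) | CC(O)C=C | starting material
5 | 4-[2-methyl-5-(propan-2-yl)-4-{[tri(propan-2-yl)silyl]oxy}phenyl]butan-2-one | CC(=O)CCc1cc(C(C)C)c(O[Si](C(C)C)(C(C)C)C(C)C)cc1C | intermediate
6 | 1,1,1-trifluoro-6-[2-methyl-5-(propan-2-yl)-4-{[tri(propan-2-yl)silyl]oxy}phenyl]hexane-2,4-dione (not isolated) | O=C(CCc1cc(C(C)C)c(O[Si](C(C)C)(C(C)C)C(C)C)cc1C)CC(=O)C(F)(F)F | intermediate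
7 | 1-diazo-4-[2-methyl-5-(propan-2-yl)-4-{[tri(propan-2-yl)silyl]oxy}phenyl]butan-2-one | [N-]=[N+]=CC(=O)CCc1cc(C(C)C)c(O[Si](C(C)C)(C(C)C)C(C)C)cc1C | intermediate
8 | norcaradiene valence isomer of 9, cyclopropane C1–C5–C6 (not isolated) | CC1=CC(O[Si](C(C)C)(C(C)C)C(C)C)=C(C(C)C)[C@@H]2[C@H]3C(=O)CC[C@@]123 | intermediate
9 | (8aR)-4-methyl-7-(propan-2-yl)-6-{[tri(propan-2-yl)silyl]oxy}-3,8a-dihydroazulen-1(2H)-one | CC1=C2CCC(=O)[C@@H]2C=C(C(C)C)C(O[Si](C(C)C)(C(C)C)C(C)C)=C1 | intermediate
10 | (1S,8aR)-1,4-dimethyl-7-(propan-2-yl)-6-{[tri(propan-2-yl)silyl]oxy}-1,2,3,8a-tetrahydroazulen-1-ol | CC1=C2CC[C@](C)(O)[C@@H]2C=C(C(C)C)C(O[Si](C(C)C)(C(C)C)C(C)C)=C1 | intermediate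
11 | (1S,8aR)-1-hydroxy-1,4-dimethyl-7-(propan-2-yl)-1,2,3,8a-tetrahydroazulen-6(5H)-one | CC1=C2CC[C@](C)(O)[C@@H]2C=C(C(C)C)C(=O)C1 | intermediate
12 | cyclic phenylboronate of 13 across O4 and O6 (not isolated) | CC1=C2CC[C@](C)(OB(c3ccccc3)O4)[C@@H]2[C@H]4[C@H](C(C)C)C(=O)C1 | intermediate
13 | (4S,5S,6S,7S)-4,6-dihydroxyguai-1(10)-en-8-one | CC1=C2CC[C@](C)(O)[C@@H]2[C@H](O)[C@H](C(C)C)C(=O)C1 | intermediate
14 | (4S,5S,6R,7R,8S)-guai-1(10)-ene-4,6,8-triol | CC1=C2CC[C@](C)(O)[C@@H]2[C@H](O)[C@H](C(C)C)[C@@H](O)C1 | intermediate
15 | 4-acetoxybenzoic acid | CC(=O)Oc1ccc(cc1)C(=O)O | starting material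
16 | (4S,5S,6R,7S,8S)-4,6-dihydroxyguai-1(10)-en-8-yl 4-acetoxybenzoate | CC1=C2CC[C@](C)(O)[C@@H]2[C@H](O)[C@H](C(C)C)[C@@H](OC(=O)c2ccc(OC(C)=O)cc2)C1 | intermediate
17 | (4S,5S,6R,7S,8S)-4,6-dihydroxyguai-1(10)-en-8-yl 4-hydroxybenzoate | CC1=C2CC[C@](C)(O)[C@@H]2[C@H](O)[C@H](C(C)C)[C@@H](OC(=O)c2ccc(O)cc2)C1 | target

## Step count and least certain steps

Total step count: 11. Longest linear sequence: 11 steps (1 to 17); 4 and 15 are bought and enter at steps 3 and 10.

Step 5 (key step). The chiral carboxylate may discriminate poorly between the carbenoid faces of a terminal, unstabilised diazoketone. Configuration at C5 may also be lost through enolisation of 9 on handling, and the carbenoid may be diverted into aromatic substitution or into addition across C1–C10. The fallback separates ring construction from asymmetric induction. Setting out from 7, decomposition with achiral Rh2(OAc)4 in CH2Cl2 would give 9 together with its mirror image, the (8aS)-azulenone F2, through the enantiomeric norcaradiene F1. The mixture would be methylated as in step 6 to 10 and its mirror image, the (1R,8aS)-carbinol F3. Preparative chromatography on a chiral stationary phase at this first configurationally stable stage returns to the route at 10.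

Step 8. Hemiester formation at the tertiary O4 may be slow. Untethered oxygen delivery, expected from the H5 face, or amine-promoted migration of the C1=C10 bond of 11 could then compete, and C7 may be protonated from the wrong face. The fallback sets out from 11 and uses alkoxide-directed nucleophilic epoxidation (t-BuOOLi, THF, −20 °C, the lithium alkoxide of O4 holding the peroxide on its own face). This would give the 6,7-epoxy ketone F4 with its oxygen on the face opposite to H5. SmI2 in THF/MeOH at −90 °C would then cleave the C7–O bond and the enolate would be protonated, which comes back at 13.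

Step 9. Ligand exchange at the hindered pseudo-axial O6 may be incomplete, so that undirected hydride transfer erodes the selectivity at C8. The fallback sets out from 13 and reverses the logic. Chelation-controlled syn reduction (Et2BOMe, NaBH4, THF/MeOH, −78 °C, Narasaka–Prasad) would give the 8-epi-triol F5. Mitsunobu esterification with 15 (PPh3, diisopropyl azodicarboxylate, toluene, 0 °C) at the less hindered C8 hydroxyl would invert C8 and come back at 16, bypassing step 10.

Step 10. Acylation may occur at O6 or at both secondary hydroxyls, or the acyl group may migrate from O8 to O6 under 4-(dimethylamino)pyridine. The fallback sets out from 14. Ketalisation of the syn-1,3 pair O4/O6 (2,2-dimethoxypropane, pyridinium p-toluenesulfonate, CH2Cl2) would give the acetonide F6, in which O8 is the only free hydroxyl. Esterification with 15 under the conditions of step 10 would give the acetonide ester F7, and 80% aqueous AcOH at rt would remove the ketal and come back at 16.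

## Further compounds

F1 | step 5 | enantiomer of norcaradiene 8 (not isolated) | CC1=CC(O[Si](C(C)C)(C(C)C)C(C)C)=C(C(C)C)[C@H]2[C@@H]3C(=O)CC[C@]123
F2 | step 5 | (8aS)-4-methyl-7-(propan-2-yl)-6-{[tri(propan-2-yl)silyl]oxy}-3,8a-dihydroazulen-1(2H)-one | CC1=C2CCC(=O)[C@H]2C=C(C(C)C)C(O[Si](C(C)C)(C(C)C)C(C)C)=C1
F3 | step 5 | (1R,8aS)-1,4-dimethyl-7-(propan-2-yl)-6-{[tri(propan-2-yl)silyl]oxy}-1,2,3,8a-tetrahydroazulen-1-ol | CC1=C2CC[C@@](C)(O)[C@H]2C=C(C(C)C)C(O[Si](C(C)C)(C(C)C)C(C)C)=C1
F4 | step 8 | 6,7-epoxy-4-hydroxyguai-1(10)-en-8-one, epoxide oxygen on the face opposite to H5 | CC1=C2CC[C@](C)(O)[C@@H]2[C@@H]3O[C@]3(C(C)C)C(=O)C1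
F5 | step 9 | (4S,5S,6R,7R,8R)-guai-1(10)-ene-4,6,8-triol (8-epi-14) | CC1=C2CC[C@](C)(O)[C@@H]2[C@H](O)[C@H](C(C)C)[C@H](O)C1
F6 | step 10 | 4,6-O-isopropylidene ketal of 14 | CC1=C2CC[C@](C)(OC(C)(C)O3)[C@@H]2[C@H]3[C@H](C(C)C)[C@@H](O)C1
F7 | step 10 | 4,6-O-isopropylidene ketal of 16 | CC1=C2CC[C@](C)(OC(C)(C)O3)[C@@H]2[C@H]3[C@H](C(C)C)[C@@H](OC(=O)c2ccc(OC(C)=O)cc2)C1
A1 | alternative 1 | alkylidenecyclopentane with C9 cis to C5, C8 diethyl acetal, C4 triethylsilyl ether and C6 tert-butyldimethylsilyl ether | C/C(CC(OCC)OCC)=C1\CC[C@](C)(O[Si](CC)(CC)CC)[C@@H]1CO[Si](C)(C)C(C)(C)C
A2 | alternative 2 | guai-1(10)-ene with free C8 hydroxyl and triethylsilyl ethers on O4 and O6 | CC1=C2CC[C@](C)(O[Si](CC)(CC)CC)[C@@H]2[C@H](O[Si](CC)(CC)CC)[C@H](C(C)C)[C@@H](O)C1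
A3 | alternative 3 | bis(tert-butyldimethylsilyl) ether of the target (O6 and phenol) | CC1=C2CC[C@](C)(O)[C@@H]2[C@H](O[Si](C)(C)C(C)(C)C)[C@H](C(C)C)[C@@H](OC(=O)c2ccc(O[Si](C)(C)C(C)(C)C)cc2)C1
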